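The retrosynthesis cuts, in one operation, the two bonds that hold the ester carbonyl carbon C1: C1–C2 to the alkyl chain and C1–O to the OCH2CH2Ar unit. This leaves carbon monoxide, tyrosol and a straight C31 hydrocarbon.
This is possible because C2–C32 of the acyl part are 31 carbons in one unbranched, heteroatom-free string ending in a methyl group. A C31 alkene with its double bond anywhere can serve once a metal can migrate to a chain end, and either end gives the same acyl group. The only ring, the 4-hydroxyphenyl ring, comes ready-made with tyrosol and is a spectator.
Thirty-one is twice sixteen less one, the carbon count of the ketone derived from two palmitic acids, so palmitone 1 is reduced to alcohol 2 and dehydrated to hentriacont-15-ene 3.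
In the forward direction the chain is completed last: 3, tyrosol 4 and carbon monoxide 5 are joined through the terminal alkene 6 to basalethanolide A 7. No ring is made at any stage.
The target has neither a stereocentre nor a C=C bond, so no stereochemistry has to be set, and the geometry of 3 disappears in the carbonylation.

Key step: step 3

Assumption: 3 is drawn and listed as the E isomer but stands for whatever mixture of E, Z and slightly migrated hentriacontenes the elimination delivers, since all of them enter the same equilibrium in step 3.

Step 1
Reactants: 1 16-hentriacontanone (palmitone)
Product: 2 hentriacontan-16-ol
Conditions: NaBH4 (1.5 equiv), THF/EtOH, 50 °C; then H2O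
Reagents that add atoms: none
Why: Borohydride reduction of an unhindered dialkyl ketone is routine, warm THF keeps the waxy substrate dissolved, and because C16 carries two identical pentadecyl chains the new carbinol carbon is not a stereocentre.

Step 2
Reactants: 2 hentriacontan-16-ol
Product: 3 (E)-hentriacont-15-ene (used as the isomer mixture obtained)
Conditions: p-TsOH·H2O (10 mol%), o-xylene, reflux, Dean–Stark trap; filtration through SiO2 (heptane)
Reagents that add atoms: none
Why: Acid-catalysed dehydration (E1 elimination) driven by azeotropic removal of water should give the alkene, the symmetric alcohol offering only the equivalent hydrogens at C15 and C17 so that the 15-ene is the sole primary product, and any E/Z scatter or acid-induced double-bond migration is harmless because step 3 equilibrates all positions.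

Step 3
Reactants: 3 (E)-hentriacont-15-ene; 4 tyrosol (4-(2-hydroxyethyl)phenol); 5 carbon monoxide
Product: 7 basalethanolide A (2-(4-hydroxyphenyl)ethyl dotriacontanoate), via hentriacont-1-ene 6 (not isolated)
Conditions: Pd(OAc)2 (2 mol%), 1,2-bis(di-tert-butylphosphinomethyl)benzene (10 mol%), MeSO3H (20 mol%), 4 (2 equiv), CO (30 bar), toluene/1,4-dioxane, 90 °C, autoclave; aqueous wash, SiO2, recrystallisation
Reagents that add atoms: none
Why: Pd(OAc)2, the diphosphine and MeSO3H should form a cationic diphosphine hydride of divalent palladium that adds across C15=C16 of 3 and then travels along the chain by fast, reversible beta-hydride elimination and reinsertion, passing through every alkene isomer down to 6 and the primary hentriacontyl complex. Migratory insertion of 5 into that primary Pd–C bond makes C1–C2, and attack of the aliphatic hydroxyl of 4 on the acyl complex makes C1–O and returns the hydride. The closest known reaction type is the isomerising alkoxycarbonylation of internal fatty alkenes and internal octenes with this same catalyst, and the longer walk should not cost rate, because 2 of the 30 double-bond positions of a C31 chain are terminal and both lead to the same C32 acyl group, a share no smaller than the single productive end of a C18 fatty ester. No ring closes and no stereocentre forms, and the E/Z identity of 3 is lost in the first insertion. Linear selectivity is needed and comes from the four tert-butyl groups on phosphorus, which make alcoholysis of any branched acyl far slower than that of the unhindered linear one, so the equilibrating pool empties through the chain end (a Curtin–Hammett situation). Selectivity for the primary alcohol over the phenol is also needed and rests on the greater nucleophilicity of the aliphatic hydroxyl in a medium too acidic for phenoxide to exist, supported by the excess of 4, which keeps alcoholysis fast, disfavours double acylation and is washed out with water afterwards.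

Compound list
1 | 16-hentriacontanone (palmitone) | CCCCCCCCCCCCCCCC(=O)CCCCCCCCCCCCCCC | starting material
2 | hentriacontan-16-ol | CCCCCCCCCCCCCCCC(O)CCCCCCCCCCCCCCC | intermediate
3 | (E)-hentriacont-15-ene (stands for the isomer mixture) | CCCCCCCCCCCCCC/C=C/CCCCCCCCCCCCCCC | intermediate
4 | tyrosol, 4-(2-hydroxyethyl)phenol | OCCc1ccc(O)cc1 | starting material
5 | carbon monoxide | [C-]#[O+] | starting material
6 | hentriacont-1-ene (free or palladium-bound, formed in the flask) | CCCCCCCCCCCCCCCCCCCCCCCCCCCCCC=C | intermediate
7 | basalethanolide A, 2-(4-hydroxyphenyl)ethyl dotriacontanoate | CCCCCCCCCCCCCCCCCCCCCCCCCCCCCCCC(=O)OCCc1ccc(O)cc1 | target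

Total step count: 3
Longest linear sequence: 3 steps (1 to 2 to 3 to 7)

Steps most likely to fail

First risk, step 3. With only two equivalents of a solid alcohol in an inert solvent, cleavage of the acyl complex may become so slow that the catalyst decays to zerovalent palladium metal before the alkene pool is drained. Competing acylation at the phenol may also erode the chemoselectivity. The fallback separates carbonylation from acyl transfer and sets out from 3. Isomerising methoxycarbonylation with 5 under the same palladium catalyst, now in methanol/toluene so that the alcohol is present in large excess as in the closest known cases, should give methyl dotriacontanoate F1. Transesterification of F1 with 4 is then catalysed by immobilised Candida antarctica lipase B in toluene/2-methyl-2-butanol at about 65 °C, with the liberated methanol taken up by molecular sieves. This enzyme type acylates the primary hydroxyl of tyrosol and leaves the phenol alone, so the fallback returns to the route at 7.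

Second risk, step 2. The dehydration may stall at the di-sec-alkyl ether or the sulfonate ester. Cationic oligomerisation of the alkene may also consume material and leave hydrocarbon impurities that are hard to remove. The fallback avoids carbocations and sets out from 2. Mesylation (MsCl, Et3N, CH2Cl2/THF, 0 °C to room temperature) should give hentriacontan-16-yl methanesulfonate F2. E2 elimination with KOtBu in warm THF should then deliver the E/Z alkene, rejoining the route at 3.

Third risk, step 1. The waxy ketone may crystallise out of the alcoholic medium. Conversion would then stay incomplete, and unreacted ketone would co-crystallise with the alcohol. The fallback bypasses the alcohol altogether and sets out from 1. Condensation with p-toluenesulfonylhydrazide in refluxing THF/EtOH should give 16-hentriacontanone p-toluenesulfonylhydrazone F3. A Shapiro reaction (n-BuLi, 2.5 equiv, TMEDA/hexane, 0 °C to room temperature) should convert F3 into (Z)-hentriacont-15-en-16-yllithium F4. Quenching with water should give mainly (Z)-hentriacont-15-ene F5. This is a geometric component of 3 and serves in step 3 unchanged, so the route is rejoined at 3.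

Further compounds
F1 | step 3 | methyl dotriacontanoate | CCCCCCCCCCCCCCCCCCCCCCCCCCCCCCCC(=O)OC
F2 | step 2 | hentriacontan-16-yl methanesulfonate | CCCCCCCCCCCCCCCC(OS(C)(=O)=O)CCCCCCCCCCCCCCC
F3 | step 1 | 16-hentriacontanone p-toluenesulfonylhydrazone | CCCCCCCCCCCCCCCC(=NNS(=O)(=O)c1ccc(C)cc1)CCCCCCCCCCCCCCC
F4 | step 1 | (Z)-hentriacont-15-en-16-yllithium | CCCCCCCCCCCCCC/C=C(\CCCCCCCCCCCCCCC)[Li]
F5 | step 1 | (Z)-hentriacont-15-ene | CCCCCCCCCCCCCC/C=C\CCCCCCCCCCCCCCC
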